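The numbers stand for no real mixture, and the outcome is calculated.

Start from the amounts: 0.10 M of L lies as solid, 0.100 M of G arrives in portions, and each L.D.G holds two L and one G.

L 0.10 M; G 0.100 M (in portions, 2); time 4.0 d; the portions of G follow each other after 1.5 h, the first at the start

    L ⇌ D, rate k1*(cs1 - [D]) while solid is left; crystals form when [D] > cs1 (cs1 = 4.0 mM, k1 = 1.33 h⁻¹)
    D + G → D.G (k2 = 10.7 M⁻¹ h⁻¹)
    L + D.G → L.D.G (k3 = 8.92 M⁻¹ h⁻¹)

- the state of affairs at 4.0 d: stopped, and by what, or still going (for what has run out or reacted, a solid counts together with what of it has only dissolved) (all of L has reacted / it is still moving / G has run out first)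
- part of the L that has turned into other species by 4.0 d (what has only dissolved does not count)
- amount of D.G at 4.0 d, in percent of the L charged
- amount of L.D.G at 4.0 d, in percent of the L charged

- percentages count the L that a species holds: one L.D.G counts as two
- solid, in amounts per volume of the solution: L
- at the start none of L is in solution
- what has only dissolved of L counts as not reacted
- the reaction counts as stopped when no species that holds the L changes by six tenths of a point or more over the second half of the time
- run time (flask): 4.0 d

Run it in slow motion, and replace the falling c(G) by its mean. L should consume about 50.0 mM of G, so take the midpoint between the full charge and that much less: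

c(G), mean = 75.0 mM

In the first instants, solid dissolves and G captures D. Set dissolution equal to capture, and c(D) levels off with a steady feed F of D.G:

c(D) = 2.49 mM
F = 2.00 mM h⁻¹

This c(D) is lower than the solubility 4.0 mM. In the middle, solid is plentiful and D.G is short-lived, with a half-life by step 3 of 0.78 h at the charged amount of L. Dissolution and step 3 both remove solid, while step 3 also removes D.G, so c(L) − c(D.G) falls at twice the feed, with no dependence on step 3.

Near the end, c(L) shrinks and step 3 slows against the feed. Call the level where solid and D.G meet in that balance the crossover concentration, c* = √(F/k3):

c* = 15.0 mM

Stepping the scaled equations by hand, I find D.G close to this crossover concentration, the level at which equal amounts of solid and D.G run step 3 as fast as the feed, as the solid vanishes. The dissolved D then passes to G. The solid lasts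

t = (c(L) + c*)/(2F) = 28.7 h

which is shorter than the run. My outcome is all of L has reacted, with D.G 17.5 % and L.D.G 82.5 %. Check the mean: c(G) at its two ends puts c* between 13.1 mM and 16.3 mM.

The forecast says all of L has reacted, with conversion 100 %, D.G 17.3 % and L.D.G 82.7 %, reasoning that “each G taken uses about two L”.

The simulation gives all of L has reacted, with conversion 100 %, D.G 17.4 % and L.D.G 82.6 %. L, the limiting reagent, ends at 0 %, and G at 41 %.

Read against c*, the 17.4 mM of D.G in this flask is 1.16 c*. Part of the reason it stands there is step 3 acting together with the low solubility of D: with step 3 struck out, D.G goes from 17.4 % to 96.3 %, and without the low solubility from 17.4 % to 99.0 %. In the neighbour flask with 0.025 M of L, the mean c(G) is 93.8 mM, so c(D) is 2.28 mM and c* plus c(D) is 18.3 mM, or 73.2 % of its L; that flask holds 67.6 % as D.G.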